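## The problem

The target is a triply oxygenated longipin-2-en-1-one. A cyclobutane (C4–C5–C11–C10) is spanned across its C4/C11 diagonal by the three-carbon enone bridge C1(=O)–C2=C3(C15), and across its C5/C10 diagonal, from the opposite face, by the four-carbon bridge C6(C12,C13)–C7–C8–C9; C14 is the methyl on C10. Four of the seven stereocentres (4R,5S,10R,11R) sit on the cyclobutane and are locked to one another by the ring fusions, so they must be created together and in one absolute sense. The other three (7S,8S,9S) are contiguous carbinol carbons with O7/O8 cis and O8/O9 trans. The lower bridge lies close to a local mirror plane of the core (C4–H on one face, C11–H on the other), so the framework gives almost no facial bias at C7–C9. The first of these centres therefore needs reagent control and must be the one that can steer the other two. The three hydroxyls must be told apart: O9 (next to quaternary C10) carries the angelate, O8 the isovalerate, and O7 (next to the gem-dimethyl carbon C6) stays free. The angelate isomerises to the tiglate with base, nucleophilic catalysts or long heating; vicinal acyl groups migrate under base; and a cation at C9 or C3 beside the strained ring invites Wagner–Meerwein shifts, so the end game must be neutral and mild. A very short skeleton synthesis is possible because the fifteen carbons are three isoprene units joined head to tail: read from C5 through C4, C3, C2, C1, C11, C10, C9, C8, C7 to C6, the chain is a farnesyl chain from its C1 to its C11. Only three bonds are missing (C5–C6, C5–C11, C4–C10), each between an alkene carbon and a carbon that can become cationic in turn.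

## Retrosynthesis

**O8–acyl bond.** The isovalerate of 20 is cut last, giving diol 18 and isovaleryl chloride 19. O8 is the only hydroxyl of the sector not adjacent to a quaternary carbon, so it can be acylated in the presence of O7. The reverse order (isovalerate first, then angelate at O9 versus O7) would require a choice between two equally hindered hydroxyls. The forward step must show kinetic selectivity for O8 and must not cause acyl migration.

**O9–acyl bond and the diol mask.** The angelate of 18 is traced through acetonide 17 to alcohol 14 and angelic acid 15, and 14 to triol 13. Only the cis-7,8 pair can close a cis-fused dioxolane, so acetonide formation singles out O9 without any selectivity between hydroxyls. The forward esterification must acylate a hindered secondary alcohol without Z-to-E isomerisation.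

**C7–O and C8–O bonds.** Both are cut at once, leading from 13 to allylic alcohol 12 (C7=C8, 9-OH). A cis-dihydroxylation delivers the 7,8-cis relationship directly, and attack anti to the C9 oxygen gives 8,9-trans. An epoxide-opening sequence could only give a 7,8-trans diol. The forward step must choose the C7=C8 bond over the C2=C3 bond, which is why C2=C3 must already be part of an enone.

**C9–H bond.** Alcohol 12 is traced to the bis-enone 9 through its C1-masked form 10. Because the core offers no facial bias, C9 is set by a chiral reduction catalyst. The two conjugated ketones are told apart by enolisability. The C9 enone has quaternary carbons at both its α′ and γ positions; the C1 enone has the C15 methyl, so only C1 can be hidden as a silyl dienol ether.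

**C7=C8 and C9=O.** Enone 9 comes from saturated diketone 7 by dehydrogenation, 7 from alcohol 6, and 6 from enone 5 by cleaving the C9–O bond, i.e. a C–H hydroxylation. C9 is the correct entry point for three reasons:
- a C9 ketone can enolise only towards C8, so the position of the new double bond is fixed;
- a C7 ketone would lead by the same logic to the wrong 8,9-cis pattern;
- a C8 ketone has two near-equivalent α-methylenes that no reagent can tell apart reliably.

The cost is a site-selective oxidation of an unactivated, neopentyl-type methylene, which is assigned to an enzyme.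

**C1=O.** Enone 5 is traced to α-longipinene 4 by allylic oxidation of the only allylic ring methylene. This step is placed first among the oxidations because the enone deactivates C2=C3 towards everything that follows.

**The skeleton (key disconnection).** All three ring-forming bonds of 4 (C5–C6, C5–C11, C4–C10) are cut at once to give (2E,6E)-farnesyl diphosphate 3. No other cut removes three rings and four stereocentres in one operation from an achiral, acyclic precursor. The forward reaction must impose one fold on the chain and close a cyclobutane by cation–olefin addition, which only a cyclase active site does.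

**The diphosphate.** 3 is traced to farnesyl chloride 2 and to commercial (2E,6E)-farnesol 1 by two functional-group interconversions that preserve the alkene geometry.

## Roads not taken

**Alternative 1:** The C5–C11 bond is cut and an NH bridge is put in its place. In the forward direction the bridging secondary amine A2 is converted by an N-acyloxy-N-alkoxyamide into an isodiazene. This loses N2, and the C5/C11 diradical recombines to the cyclobutane of A1, which already carries O9 as a silyl ether and O7/O8 as an acetonide. Its merit is that all three oxygens are in place and differentiated before the ring contraction, so no late C–H oxidation is needed; in this respect it is clearly stronger than the chosen plan. Its weak points are structural. A2 is a bridged azabicycle with seven stereocentres that has to be built by a long conventional sequence. The diradical is a 1,4-diradical whose C11 end is stabilised by the C1 carbonyl, so fragmentation across C4–C10 and loss of configuration compete with closure of a strained ring. The chosen plan sets against this a one-step, enantiospecific assembly of the whole tricycle, and pays with an oxidation sequence afterwards.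

**Alternative 2:** C8 is excised, leading back to an 8-nor tricycle with a six-membered lower ring. In the forward direction its C9 trimethylsilyl enol ether A4 is cyclopropanated (CH2I2, Et2Zn), the siloxycyclopropane is opened with FeCl3, and NaOAc eliminates HCl to give the ring-expanded cycloheptenone A3. This is reliable chemistry, and A3 is the C1-ketal of compound 9 of the chosen route. It reaches the pivotal C9 enone without any enzymatic hydroxylation and with C1 already masked, so it avoids the least certain step of the chosen plan and the masking step as well. Its cost lies in front of the key step: the 8-nor tricyclic ketone still contains the doubly bridged cyclobutane with all four core stereocentres and must itself be made by a multistep enantioselective synthesis. The chosen plan obtains the complete carbon skeleton from farnesol in three steps and has no need for a ketal, but depends on finding a hydroxylase variant.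

**Alternative 3:** The C5–C6 bond is cut. In the forward direction the silyl enol ether A6 of a cyclobutanone, bearing at C10 a side chain with the C9 silyloxy group and a C8 enone, is activated with TiCl4. It adds through C5 to the CMe2 terminus, closing the seven-membered ring of the bicyclo[4.1.1]octanedione ester A5. The merits are a cheap four-membered starting core and early placement of O9 and the C8 carbonyl. The weak points are several. A quaternary centre is formed by conjugate addition to a β,β-disubstituted enone in a medium-ring closure. The strained β-keto ester can open by retro-Claisen cleavage under Lewis acid. C9 is epimerisable next to the C8 ketone. The cyclohexenone ring (C1–C3) and O7 still have to be added afterwards. It avoids a site-selective C–H oxidation, where the chosen plan is weaker, but it is much longer and its key closure is less secure than a native enzymatic cyclisation.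

Key step: step 3

Assumption: the conifer-type α-longipinene synthase is taken to deliver the (+)-enantiomer of 4 (4R,5R,10S,11R in longipinane numbering), which is the enantiomeric series of the target; 3 is drawn as the free acid but handled as its ammonium salt.

## Route

Step 1
Reactants: 1 (2E,6E)-farnesol
Product: 2 (2E,6E)-farnesyl chloride
Conditions: NCS, Me2S, CH2Cl2, −40 to 0 °C
Reagents that add atoms: N-chlorosuccinimide, O=C1CCC(=O)N1Cl
Why: Corey–Kim chlorination of a primary allylic alcohol; chloride displaces the alkoxysulfonium group at the primary carbon, so neither allylic transposition nor loss of the 2E geometry is expected.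

Step 2
Reactants: 2 (2E,6E)-farnesyl chloride
Product: 3 (2E,6E)-farnesyl diphosphate (trisammonium salt)
Conditions: (Bu4N)3HP2O7, MeCN, rt; cation-exchange resin (NH4+ form); cellulose chromatography
Reagents that add atoms: tris(tetrabutylammonium) hydrogen diphosphate, CCCC[N+](CCCC)(CCCC)CCCC.CCCC[N+](CCCC)(CCCC)CCCC.CCCC[N+](CCCC)(CCCC)CCCC.OP(=O)([O-])OP(=O)([O-])[O-]
Why: SN2 displacement of a primary allylic chloride by the diphosphate anion, the standard access to prenyl diphosphates; ion exchange gives the water-soluble salt that the cyclase accepts.

Step 3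
Reactants: 3 (2E,6E)-farnesyl diphosphate
Product: 4 (+)-α-longipinene, (4R,5R,10S,11R)-longipin-2-ene
Conditions: recombinant α-longipinene synthase (conifer-type), MgCl2, HEPES buffer pH 7.5, 30 °C, pentane overlay
Reagents that add atoms: none
Why: This is the native reaction of a class one sesquiterpene cyclase: the magnesium-bound diphosphate ionises, return at the tertiary carbon gives the nerolidyl isomer, and its cisoid allyl cation is attacked at C5 by the distal C6=C7 alkene, forming C5–C6 and the eleven-membered ring (endo with respect to the attacking alkene). A 1,3-hydride shift from C5 to C7 moves the charge into the C3–C4–C5 allyl system, and the C10=C11 alkene attacks C5 through C11 across the ring, forming C5–C11 and the six-membered ring (6-exo mode, tertiary cation at C10). The C3=C4 alkene then captures C10 through C4 (C4–C10, 4-exo mode), a closure that only the enforced proximity in the active site makes faster than elimination, and the tertiary C3 cation loses a proton from C2. C4, C5, C10 and C11 are all set by the fold that the active-site contour imposes on the chain, and the cis ring fusions are in addition forced by the ring sizes. The selectivity needed is product partition, since the same tricyclic cation can rearrange onward to longifolene or lose a C15 proton; a wild-type enzyme or variant that favours C2 deprotonation is chosen, and the substrate contributes only its 2E,6E geometry and head-to-tail spacing. Any longifolene formed has no oxidisable allylic methylene and is removed as a hydrocarbon after step 4.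

Step 4
Reactants: 4 (+)-α-longipinene
Product: 5 (4R,5S,10R,11R)-longipin-2-en-1-one
Conditions: CrO3, 3,5-dimethylpyrazole, CH2Cl2, −20 °C
Reagents that add atoms: chromium trioxide, O=[Cr](=O)=O
Why: Chromium-mediated allylic oxidation of a trisubstituted cycloalkene at its ring methylene, the reaction that turns α-pinene into verbenone; C1 is the only allylic CH2 (C4 is a cyclobutane bridgehead, C15 a less reactive methyl) and the saturated lower bridge is not touched.

Step 5
Reactants: 5 (4R,5S,10R,11R)-longipin-2-en-1-one
Product: 6 (4R,5S,10R,11R)-9-hydroxylongipin-2-en-1-one (9R epimer drawn; either epimer serves)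
Conditions: P450 BM3 (CYP102A1) variant selected from a mutant panel for C9 hydroxylation, NADP+ (cat.), glucose, glucose dehydrogenase, air, phosphate buffer pH 8, DMSO (2% v/v), 25 °C
Reagents that add atoms: dioxygen, O=O
Why: Cytochrome P450 hydroxylation of an unactivated methylene by hydrogen abstraction and oxygen rebound, a reaction type established for rigid terpenoid ketones and lactones, with the site set by active-site mutations. The C1 carbonyl provides a polar anchor that should hold the distal lower bridge over the haem, and the conjugated C2=C3 bond is too electron-poor to be epoxidised. The C9 configuration is erased in step 6.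

Step 6
Reactants: 6 (4R,5S,10R,11R)-9-hydroxylongipin-2-en-1-one
Product: 7 (4R,5S,10R,11R)-longipin-2-ene-1,9-dione
Conditions: Dess–Martin periodinane, CH2Cl2, rt
Reagents that add atoms: none
Why: Dess–Martin oxidation of a hindered secondary alcohol under neutral conditions; the only α-stereocentre of the new ketone (C10) is quaternary and cannot epimerise.

Step 7
Reactants: 7 (4R,5S,10R,11R)-longipin-2-ene-1,9-dione
Product: 9 (4R,5S,10R,11R)-longipina-2,7-diene-1,9-dione, via C9 trimethylsilyl enol ether 8 (not isolated)
Conditions: LiN(SiMe3)2, TMSCl, THF, −78 °C; then Pd(OAc)2, MeCN, rt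
Reagents that add atoms: none
Why: Saegusa–Ito dehydrogenation; the C9 ketone can enolise only towards C8 because C10 is quaternary, and kinetic α-deprotonation of the saturated ketone outpaces γ-deprotonation of the C1 enone. C6 is quaternary, so oxidation cannot go on to a dienone.

Step 8
Reactants: 9 (4R,5S,10R,11R)-longipina-2,7-diene-1,9-dione
Product: 10 (4R,5S,10R,11R)-1-(tert-butyldimethylsilyloxy)longipina-1,3(15),7-trien-9-one
Conditions: TBSOTf, Et3N, CH2Cl2, 0 °C
Reagents that add atoms: tert-butyldimethylsilyl trifluoromethanesulfonate, CC(C)(C)[Si](C)(C)OS(=O)(=O)C(F)(F)F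
Why: Soft enolisation to a silyl dienol ether; only the C1 enone has an acidic γ-hydrogen (on C15), whereas the C9 enone has quaternary carbons at both α′ (C10) and γ (C6) and cannot enolise. C1 alone is thereby masked against hydride.

Step 9
Reactants: 10 (4R,5S,10R,11R)-1-(tert-butyldimethylsilyloxy)longipina-1,3(15),7-trien-9-one
Product: 12 (4R,5S,9R,10R,11R)-9-hydroxylongipina-2,7-dien-1-one, via silyl dienol ether alcohol 11 (not isolated)
Conditions: (S)-Me-CBS oxazaborolidine (0.2 equiv), catecholborane, toluene, −78 °C; then MeOH; 1 M HCl, THF, 0 °C
Reagents that add atoms: none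
Why: Corey–Bakshi–Shibata reduction of the only free ketone; with quaternary C10 as the large flank and vinylic C8 as the small one, the (S)-catalyst should deliver hydride to the C4-side face and place O9 on the C11 side (9R here, 9S once C8 is oxygenated). Catecholborane at −78 °C does not hydroborate the diene. Brief acidic work-up hydrolyses the dienol ether and returns the conjugated C1 enone.

Step 10
Reactants: 12 (4R,5S,9R,10R,11R)-9-hydroxylongipina-2,7-dien-1-one
Product: 13 (4R,5S,7S,8S,9S,10R,11R)-7,8,9-trihydroxylongipin-2-en-1-one
Conditions: OsO4 (cat.), NMO, acetone/H2O, 0 °C to rt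
Reagents that add atoms: osmium tetroxide, O=[Os](=O)(=O)=O; N-methylmorpholine N-oxide, C[N+]1([O-])CCOCC1; water, O
Why: Catalytic osmylation; the isolated cis-disubstituted C7=C8 bond should react far faster than the electron-poor, trisubstituted C2=C3 bond of the enone. OsO4 adds anti to the allylic C9 hydroxyl (the empirical rule for allylic alcohols), so both new oxygens land on the C4-side face, giving the 7,8-cis/8,9-trans triol.

Step 11
Reactants: 13 (4R,5S,7S,8S,9S,10R,11R)-7,8,9-trihydroxylongipin-2-en-1-one
Product: 14 (4R,5S,7S,8R,9S,10R,11R)-9-hydroxy-7,8-(isopropylidenedioxy)longipin-2-en-1-one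
Conditions: 2,2-dimethoxypropane, PPTS (cat.), acetone, rt
Reagents that add atoms: 2,2-dimethoxypropane, COC(C)(C)OC
Why: Acid-catalysed transacetalisation; only the cis-7,8-diol closes an unstrained cis-fused dioxolane, whereas the trans-8,9 pair and the 7,9 pair would give strained rings, so O9 alone remains free.

Step 12
Reactants: 14 (4R,5S,7S,8R,9S,10R,11R)-9-hydroxy-7,8-(isopropylidenedioxy)longipin-2-en-1-one; 15 angelic acid, (Z)-2-methylbut-2-enoic acid
Product: 17 (4R,5S,7S,8S,9S,10R,11R)-9-angeloyloxy-7,8-(isopropylidenedioxy)longipin-2-en-1-one, via angelic 2,4,6-trichlorobenzoic mixed anhydride 16 (not isolated)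
Conditions: 15, 2,4,6-trichlorobenzoyl chloride, Et3N, toluene, rt; then 14, toluene, 80 °C (no DMAP)
Reagents that add atoms: none
Why: Yamaguchi-type mixed-anhydride esterification, the usual way to place an angelate on a hindered secondary alcohol; the alcohol attacks the less shielded angeloyl carbonyl of 16. Leaving out nucleophilic catalysts avoids the addition–elimination path that turns angelate into tiglate.

Step 13
Reactants: 17 (4R,5S,7S,8S,9S,10R,11R)-9-angeloyloxy-7,8-(isopropylidenedioxy)longipin-2-en-1-one
Product: 18 (4R,5S,7S,8S,9S,10R,11R)-9-angeloyloxy-7,8-dihydroxylongipin-2-en-1-one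
Conditions: AcOH/H2O (4:1), 40 °C
Reagents that add atoms: none
Why: Mild acidic hydrolysis of an isopropylidene acetal; the conjugated ester and the enone tolerate aqueous acetic acid, and acid-mediated acyl migration across the trans-8,9 pair is slow.

Step 14
Reactants: 18 (4R,5S,7S,8S,9S,10R,11R)-9-angeloyloxy-7,8-dihydroxylongipin-2-en-1-one; 19 isovaleryl chloride
Product: 20 (4R,5S,7S,8S,9S,10R,11R)-9-angeloyloxy-7-hydroxy-8-isovaleroyloxylongipin-2-en-1-one (CNP0251293.1)
Conditions: 19 (1.1 equiv), pyridine, CH2Cl2, −30 to 0 °C
Reagents that add atoms: none
Why: Kinetically controlled acylation; O8 is flanked by two CH carbons whereas O7 sits next to the gem-dimethyl carbon C6, so the acid chloride should select O8. Low temperature and the absence of DMAP protect the angelate geometry and limit acyl migration.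

## Compound list

1 | (2E,6E)-farnesol | CC(C)=CCC/C(C)=C/CC/C(C)=C/CO | starting material
2 | (2E,6E)-farnesyl chloride | CC(C)=CCC/C(C)=C/CC/C(C)=C/CCl | intermediate
3 | (2E,6E)-farnesyl diphosphate (free acid drawn, used as trisammonium salt) | CC(C)=CCC/C(C)=C/CC/C(C)=C/COP(=O)(O)OP(=O)(O)O | intermediate
4 | (+)-α-longipinene, (4R,5R,10S,11R)-longipin-2-ene | C1CCC(C)(C)[C@@H]2[C@H]3CC=C(C)[C@@H]2[C@@]13C | intermediate
5 | (4R,5S,10R,11R)-longipin-2-en-1-one | C1CCC(C)(C)[C@@H]2[C@H]3C(=O)C=C(C)[C@@H]2[C@@]13C | intermediate
6 | (4R,5S,10R,11R)-9-hydroxylongipin-2-en-1-one (9R epimer drawn) | O[C@@H]1CCC(C)(C)[C@@H]2[C@H]3C(=O)C=C(C)[C@@H]2[C@@]13C | intermediate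
7 | (4R,5S,10R,11R)-longipin-2-ene-1,9-dione | O=C1CCC(C)(C)[C@@H]2[C@H]3C(=O)C=C(C)[C@@H]2[C@@]13C | intermediate
8 | 9-(trimethylsilyloxy)longipina-2,8-dien-1-one | C[Si](C)(C)OC1=CCC(C)(C)[C@@H]2[C@H]3C(=O)C=C(C)[C@@H]2[C@@]13C | intermediate (not isolated)
9 | (4R,5S,10R,11R)-longipina-2,7-diene-1,9-dione | O=C1C=CC(C)(C)[C@@H]2[C@H]3C(=O)C=C(C)[C@@H]2[C@@]13C | intermediate
10 | (4R,5S,10R,11R)-1-(tert-butyldimethylsilyloxy)longipina-1,3(15),7-trien-9-one | O=C1C=CC(C)(C)[C@@H]2[C@H]3C(O[Si](C)(C)C(C)(C)C)=CC(=C)[C@@H]2[C@@]13C | intermediate
11 | (9R)-1-(tert-butyldimethylsilyloxy)longipina-1,3(15),7-trien-9-ol | O[C@@H]1C=CC(C)(C)[C@@H]2[C@H]3C(O[Si](C)(C)C(C)(C)C)=CC(=C)[C@@H]2[C@@]13C | intermediate (not isolated)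
12 | (4R,5S,9R,10R,11R)-9-hydroxylongipina-2,7-dien-1-one | O[C@@H]1C=CC(C)(C)[C@@H]2[C@H]3C(=O)C=C(C)[C@@H]2[C@@]13C | intermediate
13 | (4R,5S,7S,8S,9S,10R,11R)-7,8,9-trihydroxylongipin-2-en-1-one | O[C@@H]1[C@@H](O)[C@@H](O)C(C)(C)[C@@H]2[C@H]3C(=O)C=C(C)[C@@H]2[C@@]13C | intermediate
14 | (4R,5S,7S,8R,9S,10R,11R)-9-hydroxy-7,8-(isopropylidenedioxy)longipin-2-en-1-one | O[C@@H]1[C@@H](OC(C)(C)O4)[C@@H]4C(C)(C)[C@@H]2[C@H]3C(=O)C=C(C)[C@@H]2[C@@]13C | intermediate
15 | angelic acid, (Z)-2-methylbut-2-enoic acid | C/C=C(/C)C(=O)O | starting material
16 | (Z)-2-methylbut-2-enoic 2,4,6-trichlorobenzoic anhydride | C/C=C(/C)C(=O)OC(=O)c1c(Cl)cc(Cl)cc1Cl | intermediate (not isolated)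
17 | (4R,5S,7S,8S,9S,10R,11R)-9-angeloyloxy-7,8-(isopropylidenedioxy)longipin-2-en-1-one | C/C=C(/C)C(=O)O[C@@H]1[C@@H](OC(C)(C)O4)[C@@H]4C(C)(C)[C@@H]2[C@H]3C(=O)C=C(C)[C@@H]2[C@@]13C | intermediate
18 | (4R,5S,7S,8S,9S,10R,11R)-9-angeloyloxy-7,8-dihydroxylongipin-2-en-1-one | C/C=C(/C)C(=O)O[C@@H]1[C@@H](O)[C@@H](O)C(C)(C)[C@@H]2[C@H]3C(=O)C=C(C)[C@@H]2[C@@]13C | intermediate
19 | isovaleryl chloride | CC(C)CC(=O)Cl | starting material
20 | (4R,5S,7S,8S,9S,10R,11R)-9-angeloyloxy-7-hydroxy-8-isovaleroyloxylongipin-2-en-1-one (CNP0251293.1) | C/C=C(/C)C(=O)O[C@@H]1[C@@H](OC(=O)CC(C)C)[C@@H](O)C(C)(C)[C@@H]2[C@H]3C(=O)C=C(C)[C@@H]2[C@@]13C | target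

## Step count and least certain steps

Total step count: 14. Longest linear sequence: 14 steps (1 to 20); 15 and 19 enter directly in steps 12 and 14.

**Step 5 (C9 hydroxylation).** The most likely failure is oxidation at another position: the allylic C15 methyl, or the C8 methylene, which is less hindered and further from the carbonyl than C9. Low turnover on a compact hydrocarbon-like ketone is also possible. No variant with this selectivity is known in advance, so this step depends on screening and is the weakest point of the route.

The fallback replaces the enzyme by reagent chemistry that accepts oxidation at C8 and then moves the oxygen. It sets out from 5 and returns at 9.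
- Oxidation of 5 with Fe(PDP)(MeCN)2(SbF6)2, H2O2 and AcOH at the most electron-rich, least hindered methylene should give longipin-2-ene-1,8-dione F1.
- Kinetic enolisation towards the less shielded C9 side (LiN(SiMe3)2, PhNTf2) gives 1-oxolongipina-2,8-dien-8-yl triflate F2.
- Formate reduction (Pd(OAc)2, PPh3, HCO2H, Bu3N) gives longipina-2,8-dien-1-one F3.
- mCPBA epoxidises only the isolated alkene, giving 8,9-epoxylongipin-2-en-1-one F4.
- Sodium phenylselenide ((PhSe)2, NaBH4, EtOH) opens F4 at the less hindered C8, giving 9-hydroxy-8-(phenylselanyl)longipin-2-en-1-one F5.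
- Dess–Martin oxidation gives 8-(phenylselanyl)longipin-2-ene-1,9-dione F6.
- H2O2 triggers selenoxide syn-elimination towards C7 and delivers 9.

The uncertain point of this detour is the direction of enolisation of F1.

**Step 3 (key step).** The most likely failure is diversion of the tricyclic cation into onward rearrangement (longifolene) or alternative deprotonation instead of loss of the C2 proton. Slow turnover through diphosphate inhibition is also possible. Both arise because the final partition is decided only by the active site. The fallback changes from the cell-free reaction to whole-cell production: a microbial host with a heterologous mevalonate pathway forms 3 inside the cell and the co-expressed cyclase (or a variant with a narrower product spectrum) converts it under continuous two-phase extraction. It sets out from 3, now generated in vivo, and returns at 4; no new compound arises (F0).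

**Step 9 (C9 reduction).** The most likely failure is weak or reversed facial discrimination, because the ranking of a quaternary carbon against a vinylic carbon as the larger flank is not secure. Incomplete re-conjugation during hydrolysis is a second possibility. The fallback gives up catalyst control for separation and recycling. It sets out from 10 and returns at 12. Luche reduction (NaBH4, CeCl3·7H2O, MeOH) gives 11 together with its C9 epimer, (9S)-1-(tert-butyldimethylsilyloxy)longipina-1,3(15),7-trien-9-ol F7. Acidic hydrolysis gives 12 and (9S)-9-hydroxylongipina-2,7-dien-1-one F8. After chromatographic separation, F8 is re-oxidised with MnO2 to 9 and recycled.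

**Step 10 (dihydroxylation).** The most likely failure is erosion of anti selectivity, because a free allylic hydroxyl can hydrogen-bond to the oxidant and draw it to its own face. The fallback adds steric direction. It sets out from 12 and returns at 14.
- Silylation (TBSOTf, 2,6-lutidine) gives 9-(tert-butyldimethylsilyloxy)longipina-2,7-dien-1-one F9.
- OsO4/NMO gives 9-(tert-butyldimethylsilyloxy)-7,8-dihydroxylongipin-2-en-1-one F10.
- 2,2-Dimethoxypropane/PPTS gives 9-(tert-butyldimethylsilyloxy)-7,8-(isopropylidenedioxy)longipin-2-en-1-one F11.
- Bu4NF/AcOH releases 14.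

**Step 12 (angeloylation).** The most likely failure is incomplete acylation of the doubly flanked O9, with Z-to-E isomerisation of the acyl group at the temperature needed to force it. The fallback builds the double bond on the ester instead of transferring it. It sets out from 14 and returns at 17. Esterification with 2-(diphenoxyphosphoryl)propanoic acid (DCC, DMAP) gives the 9-O-[2-(diphenoxyphosphoryl)propanoyl] acetonide F12. A Z-selective Horner–Wadsworth–Emmons reaction of this diaryl phosphonate with acetaldehyde (NaH, THF, −78 °C) gives 17.

**Step 14 (isovaleroylation).** The most likely failure is acylation at O7 or at both hydroxyls, or base-promoted migration of the isovaleroyl group from O8 to O7 or of the angeloyl group from O9 to O8, since all three oxygens are vicinal. The fallback activates one oxygen selectively. It sets out from 18 and returns at 20. Bu2SnO (toluene/MeOH, reflux) gives the 7,8-O-dibutylstannylene acetal of 18, F13. Isovaleryl chloride in toluene at 0 °C then acylates the less hindered tin-bound oxygen, O8.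

## Further compounds

F1 | step 5 | (4R,5S,10R,11R)-longipin-2-ene-1,8-dione | C1C(=O)CC(C)(C)[C@@H]2[C@H]3C(=O)C=C(C)[C@@H]2[C@@]13C
F2 | step 5 | 1-oxolongipina-2,8-dien-8-yl trifluoromethanesulfonate | C1=C(OS(=O)(=O)C(F)(F)F)CC(C)(C)[C@@H]2[C@H]3C(=O)C=C(C)[C@@H]2[C@@]13C
F3 | step 5 | (4R,5S,10R,11R)-longipina-2,8-dien-1-one | C1=CCC(C)(C)[C@@H]2[C@H]3C(=O)C=C(C)[C@@H]2[C@@]13C
F4 | step 5 | 8,9-epoxylongipin-2-en-1-one (either epoxide face) | C15OC5CC(C)(C)[C@@H]2[C@H]3C(=O)C=C(C)[C@@H]2[C@@]13C
F5 | step 5 | trans-9-hydroxy-8-(phenylselanyl)longipin-2-en-1-one (from either epoxide) | OC1C([Se]c5ccccc5)CC(C)(C)[C@@H]2[C@H]3C(=O)C=C(C)[C@@H]2[C@@]13C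
F6 | step 5 | 8-(phenylselanyl)longipin-2-ene-1,9-dione | O=C1C([Se]c5ccccc5)CC(C)(C)[C@@H]2[C@H]3C(=O)C=C(C)[C@@H]2[C@@]13C
F0 | step 3 | none | none
F7 | step 9 | (9S)-1-(tert-butyldimethylsilyloxy)longipina-1,3(15),7-trien-9-ol | O[C@H]1C=CC(C)(C)[C@@H]2[C@H]3C(O[Si](C)(C)C(C)(C)C)=CC(=C)[C@@H]2[C@@]13C
F8 | step 9 | (4R,5S,9S,10R,11R)-9-hydroxylongipina-2,7-dien-1-one | O[C@H]1C=CC(C)(C)[C@@H]2[C@H]3C(=O)C=C(C)[C@@H]2[C@@]13C
F9 | step 10 | (9R)-9-(tert-butyldimethylsilyloxy)longipina-2,7-dien-1-one | CC(C)(C)[Si](C)(C)O[C@@H]1C=CC(C)(C)[C@@H]2[C@H]3C(=O)C=C(C)[C@@H]2[C@@]13C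
F10 | step 10 | 9-(tert-butyldimethylsilyloxy)-7,8-dihydroxylongipin-2-en-1-one | CC(C)(C)[Si](C)(C)O[C@@H]1[C@@H](O)[C@@H](O)C(C)(C)[C@@H]2[C@H]3C(=O)C=C(C)[C@@H]2[C@@]13C
F11 | step 10 | 9-(tert-butyldimethylsilyloxy)-7,8-(isopropylidenedioxy)longipin-2-en-1-one | CC(C)(C)[Si](C)(C)O[C@@H]1[C@@H](OC(C)(C)O4)[C@@H]4C(C)(C)[C@@H]2[C@H]3C(=O)C=C(C)[C@@H]2[C@@]13C
F12 | step 12 | 9-O-[2-(diphenoxyphosphoryl)propanoyl]-7,8-(isopropylidenedioxy)longipin-2-en-1-one (epimers at the phosphonate carbon) | CC(P(=O)(Oc5ccccc5)Oc5ccccc5)C(=O)O[C@@H]1[C@@H](OC(C)(C)O4)[C@@H]4C(C)(C)[C@@H]2[C@H]3C(=O)C=C(C)[C@@H]2[C@@]13C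
F13 | step 14 | 7,8-O-dibutylstannylene acetal of 18 | C/C=C(/C)C(=O)O[C@@H]1[C@@H](O[Sn](CCCC)(CCCC)O4)[C@@H]4C(C)(C)[C@@H]2[C@H]3C(=O)C=C(C)[C@@H]2[C@@]13C
A1 | alternative 1 | 9-(tert-butyldimethylsilyloxy)-7,8-(isopropylidenedioxy)longipin-2-en-1-one | CC(C)(C)[Si](C)(C)O[C@@H]1[C@@H](OC(C)(C)O4)[C@@H]4C(C)(C)[C@@H]2[C@H]3C(=O)C=C(C)[C@@H]2[C@@]13C
A2 | alternative 1 | C5,C11-imino-bridged precursor amine (NH between C5 and C11 in place of the C5–C11 bond) | CC(C)(C)[Si](C)(C)O[C@@H]1[C@@H](OC(C)(C)O4)[C@@H]4C(C)(C)[C@@H]2N[C@H]3C(=O)C=C(C)[C@@H]2[C@@]13C
A3 | alternative 2 | longipina-2,7-diene-1,9-dione 1-ethylene ketal | O=C1C=CC(C)(C)[C@@H]2[C@H]3C4(OCCO4)C=C(C)[C@@H]2[C@@]13C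
A4 | alternative 2 | C9 trimethylsilyl enol ether of the 8-nor tricyclic ketone, C1 ethylene ketal | C[Si](C)(C)OC1=CC(C)(C)[C@@H]2[C@H]3C4(OCCO4)C=C(C)[C@@H]2[C@@]13C
A5 | alternative 3 | ethyl 5-(tert-butyldimethylsilyloxy)-2,2,6-trimethyl-4,8-dioxobicyclo[4.1.1]octane-7-carboxylate | CC(C)(C)[Si](C)(C)O[C@@H]1C(=O)CC(C)(C)[C@H]2C(=O)[C@]1(C)[C@@H]2C(=O)OCC
A6 | alternative 3 | ethyl 2-methyl-2-[1-(tert-butyldimethylsilyloxy)-4-methyl-2-oxopent-3-enyl]-3-(trimethylsilyloxy)cyclobut-3-ene-1-carboxylate | CC(C)(C)[Si](C)(C)O[C@H](C(=O)C=C(C)C)[C@]1(C)C(O[Si](C)(C)C)=C[C@H]1C(=O)OCC
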